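**Retrosynthetic overview**

1. Endgame: one hydrogenation sets C20 and saturates C6=C7; the C3–C18 bond comes from a vinylogous Mannich addition of a 2-silyloxyfuran to the C3=N4 iminium ion, unveiled by decarbonylation of a C3 carboxyl placeholder.
2. Key disconnection: N4–C9a and C5–C6 (C5 enters as formaldehyde). An acyclic primary amine carrying a C9a mesylate and a (Z)-vinylsilane at C6 folds into the pyrrolo[1,2-a]azepine in one pot, pyrrolidine first (SN2), then azepine (Mannich-type closure).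
3. Enabling feature: N4 is the ring-fusion tertiary amine; its azepane neighbour C5 is an unsubstituted CH2 bonded to C6 (an aminomethyl, formaldiminium retron), and its neighbour C9a is a secondary carbon shared by the pyrrolidine and azepane rings (an SN2 retron). The silyl group on C6 and the ester on C3 are temporary activators.
4. Acyclic precursor: C9a–OH and C11–OH from a double CBS reduction of a 1,4-diketone (C11–OH closes the side-chain lactone); the diketone from two organozinc acylations of a succinate; C9 and C10 from an Evans alkylation with an α-triflyloxy ester.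
5. Ring order: side-chain γ-lactone, pyrrolidine, azepine, then the lactone on C3.

Key step: step 10

Remark: numbering follows the pyrrolo[1,2-a]azepine core (C1–C3, N4, C5–C9, C9a); C10 is the CH(Et) carbon, C11 and C13 are the carbinol and methyl-bearing carbons of its lactone, C18 and C20 those of the lactone on C3. Building blocks 2, 5, 9, 14 and 26 are assumed purchasable, and the C3 configuration brought in by 14 is immaterial because C3 becomes sp2 in step 13.

**Route**

Step 1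
Reactants: 1 (S)-4-benzyl-1,3-oxazolidin-2-one; 2 5-(trimethylsilyl)pent-4-ynoic acid
Product: 4 (S)-4-benzyl-3-[5-(trimethylsilyl)pent-4-ynoyl]-1,3-oxazolidin-2-one, via mixed pivalic anhydride 3 (not isolated)
Conditions: t-BuCOCl, Et3N, THF, −20 °C; then 1, LiCl, −20 °C → rt
Reagents that add atoms: none
Why: N-acylation of the oxazolidinone through the mixed pivalic anhydride (LiCl-assisted acyl transfer) is the standard mild way to attach the Evans auxiliary, and no stereocenter is formed.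

Step 2
Reactants: 5 tert-butyl (S)-2-hydroxybutanoate
Product: 6 tert-butyl (S)-2-(trifluoromethanesulfonyloxy)butanoate
Conditions: Tf2O, 2,6-lutidine, CH2Cl2, −78 → 0 °C
Reagents that add atoms: trifluoromethanesulfonic anhydride, O=S(=O)(OS(=O)(=O)C(F)(F)F)C(F)(F)F
Why: O-sulfonylation of the α-hydroxy ester leaves the C–O bond untouched, so the configuration is retained and the carbinol carbon (future C10) becomes an activated SN2 electrophile.

Step 3
Reactants: 4 (S)-4-benzyl-3-[5-(trimethylsilyl)pent-4-ynoyl]-1,3-oxazolidin-2-one; 6 tert-butyl (S)-2-(trifluoromethanesulfonyloxy)butanoate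
Product: 8 tert-butyl (2S,3R)-3-{[(S)-4-benzyl-2-oxo-1,3-oxazolidin-3-yl]carbonyl}-2-ethyl-6-(trimethylsilyl)hex-5-ynoate, via sodium enolate 7 (not isolated)
Conditions: NaN(SiMe3)2, THF, −78 °C; then 6, −78 → −30 °C
Reagents that add atoms: none
Why: In this Evans alkylation the chelated (Z)-enolate should be attacked on the face opposite the benzyl group (sets C9 as R), while the α-triflyloxy ester is displaced by SN2 with inversion (sets C10 as S), which gives the anti-2,3-disubstituted succinate.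

Step 4
Reactants: 8 tert-butyl (2S,3R)-3-{[(S)-4-benzyl-2-oxo-1,3-oxazolidin-3-yl]carbonyl}-2-ethyl-6-(trimethylsilyl)hex-5-ynoate; 9 methyl (R)-3-bromo-2-methylpropanoate
Product: 12 methyl (2S,5S,6R)-6-{[(S)-4-benzyl-2-oxo-1,3-oxazolidin-3-yl]carbonyl}-5-ethyl-2-methyl-4-oxo-9-(trimethylsilyl)non-8-ynoate, via organozinc bromide 10 (not isolated), via acid chloride 11 (not isolated)
Conditions: 9, Zn dust, I2 (5 mol %), DMA, 80 °C; separately 8, SOCl2 (neat), rt, then evaporation; then both, Pd(PPh3)4 (5 mol %), THF/DMA, 0 °C → rt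
Reagents that add atoms: none
Why: SOCl2 should convert the tert-butyl ester directly into the acid chloride while the imide stays inert, and Negishi-type acylation of the β-zincio ester under zerovalent palladium catalysis then gives the γ-keto ester, with C13 carried in unchanged from 9 and C9 and C10 not exposed to base.

Step 5
Reactants: 12 methyl (2S,5S,6R)-6-{[(S)-4-benzyl-2-oxo-1,3-oxazolidin-3-yl]carbonyl}-5-ethyl-2-methyl-4-oxo-9-(trimethylsilyl)non-8-ynoate
Product: 13 methyl (2S,5S,6R)-5-ethyl-6-[(ethylsulfanyl)carbonyl]-2-methyl-4-oxo-9-(trimethylsilyl)non-8-ynoate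
Conditions: EtSH, n-BuLi, THF, −78 → 0 °C
Reagents that add atoms: ethanethiol, CCS
Why: Thiolate cleavage of the N-acyl oxazolidinone at the exocyclic carbonyl (transthioesterification) removes the auxiliary without hydroxide, which spares the silylalkyne and the α-stereocenters, and gives a thioester ready for ketone synthesis.

Step 6
Reactants: 13 methyl (2S,5S,6R)-5-ethyl-6-[(ethylsulfanyl)carbonyl]-2-methyl-4-oxo-9-(trimethylsilyl)non-8-ynoate; 14 methyl (S)-2-[(tert-butoxycarbonyl)amino]-4-iodobutanoate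
Product: 16 dimethyl (2S,5S,6R,10S)-10-[(tert-butoxycarbonyl)amino]-5-ethyl-2-methyl-4,7-dioxo-6-[3-(trimethylsilyl)prop-2-yn-1-yl]undecanedioate, via organozinc iodide 15 (not isolated)
Conditions: 14, Zn dust (activated with BrCH2CH2Br and Me3SiCl), DMF, rt; then 13, PdCl2(PPh3)2 (10 mol %), toluene/DMF, rt
Reagents that add atoms: none
Why: The Fukuyama coupling of a thioester with a functionalized alkylzinc iodide should give the C9a ketone chemoselectively beside the other ketone, the esters and the carbamate, and no stereocenter is formed (C3 is only a placeholder).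

Step 7
Reactants: 16 dimethyl (2S,5S,6R,10S)-10-[(tert-butoxycarbonyl)amino]-5-ethyl-2-methyl-4,7-dioxo-6-[3-(trimethylsilyl)prop-2-yn-1-yl]undecanedioate
Product: 18 methyl (2S,5R,6R,7S)-2-[(tert-butoxycarbonyl)amino]-5-hydroxy-7-[(2R,4S)-4-methyl-5-oxooxolan-2-yl]-6-[3-(trimethylsilyl)prop-2-yn-1-yl]nonanoate, via dihydroxy diester 17 (not isolated)
Conditions: (S)-2-methyl-CBS-oxazaborolidine (2 equiv), catecholborane (3 equiv), toluene, −78 → −40 °C; MeOH; then pyridinium p-toluenesulfonate (cat.), CH2Cl2, rt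
Reagents that add atoms: none
Why: In this Corey–Bakshi–Shibata reduction both ketones have a branched large arm (C9 or C10) and a CH2 small arm, so the (S)-catalyst should give the (R)-carbinol at C11 (also the Felkin–Anh sense) and at C9a (catalyst control over a weak opposite substrate bias); the C11 hydroxyl then closes the γ-lactone onto the methyl ester, while the C9a hydroxyl, which could only form a slower six-membered lactone, should stay free.

Step 8
Reactants: 18 methyl (2S,5R,6R,7S)-2-[(tert-butoxycarbonyl)amino]-5-hydroxy-7-[(2R,4S)-4-methyl-5-oxooxolan-2-yl]-6-[3-(trimethylsilyl)prop-2-yn-1-yl]nonanoate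
Product: 19 methyl (2S,5R,6R,7S)-2-[(tert-butoxycarbonyl)amino]-5-hydroxy-7-[(2R,4S)-4-methyl-5-oxooxolan-2-yl]-6-[(Z)-3-(trimethylsilyl)prop-2-en-1-yl]nonanoate
Conditions: H2 (1 atm), Pd/CaCO3 poisoned with Pb(OAc)2 (Lindlar catalyst), quinoline, EtOAc, rt
Reagents that add atoms: none
Why: syn-Semihydrogenation of the 1-silylalkyne on the poisoned palladium surface should give the (Z)-alkenylsilane needed for the cyclization, without touching any sp3 stereocenter.

Step 9
Reactants: 19 methyl (2S,5R,6R,7S)-2-[(tert-butoxycarbonyl)amino]-5-hydroxy-7-[(2R,4S)-4-methyl-5-oxooxolan-2-yl]-6-[(Z)-3-(trimethylsilyl)prop-2-en-1-yl]nonanoate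
Product: 20 methyl (2S,5R,6R,7S)-2-[(tert-butoxycarbonyl)amino]-5-(methanesulfonyloxy)-7-[(2R,4S)-4-methyl-5-oxooxolan-2-yl]-6-[(Z)-3-(trimethylsilyl)prop-2-en-1-yl]nonanoate
Conditions: MsCl, Et3N, CH2Cl2, 0 °C
Reagents that add atoms: methanesulfonyl chloride, CS(=O)(=O)Cl
Why: O-Sulfonylation proceeds with retention at C9a, and the carbamate N–H is not nucleophilic enough to cyclize under these conditions.

Step 10
Reactants: 20 methyl (2S,5R,6R,7S)-2-[(tert-butoxycarbonyl)amino]-5-(methanesulfonyloxy)-7-[(2R,4S)-4-methyl-5-oxooxolan-2-yl]-6-[(Z)-3-(trimethylsilyl)prop-2-en-1-yl]nonanoate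
Product: 24 methyl (3S,9R,9aS)-9-{(1S)-1-[(2R,4S)-4-methyl-5-oxooxolan-2-yl]propyl}-2,3,5,8,9,9a-hexahydro-1H-pyrrolo[1,2-a]azepine-3-carboxylate, via ammonium trifluoroacetate 21 (not isolated), via pyrrolidine 22 (not isolated), via methyleneiminium ion 23 (not isolated)
Conditions: TFA, CH2Cl2, 0 °C, then evaporation; (CH2O)n, i-Pr2NEt (1.1 equiv), MeCN, 25 → 80 °C
Reagents that add atoms: formaldehyde (charged as paraformaldehyde), C=O
Why: Acid removes the Boc group, the freed primary amine displaces the C9a mesylate intramolecularly to give the salt of pyrrolidine 22, this secondary ammonium ion condenses with formaldehyde to the N-methyleneiminium ion 23, and the (Z)-vinylsilane attacks the iminium carbon through its silicon-bearing carbon C6, the β-silyl cation at C7 then losing the Me3Si group to leave the C6=C7 alkene of 24. The closest known reaction types are the cyclization of amino sulfonates to pyrrolidines and the iminium ion–vinylsilane cyclization (a silicon-terminated Mannich-type cationic π-cyclization in its endocyclic mode) run under the usual amine salt–paraformaldehyde conditions. The pyrrolidine closes 5-exo-tet through N4–C9a and the azepine closes 7-endo-trig through C5–C6, with N4–C5 made in the same pot by the condensation. The only new stereocenter, C9a, is fixed by stereospecific inversion of the (R)-mesylate to the (S)-amine, while C9, C10, C11 and C13 are spectators and the alkene-forming closure creates no stereocenter. The step needs ring-size selectivity, which the silicon secures because only bond formation at C6 gives a β-silyl-stabilized cation (attack through C7 would give a six-membered ring via an unstabilized α-silyl cation), and it needs the events in the right order, which the chain length secures because the nitrogen cannot reach the alkene through anything smaller than a ten-membered ring until the pyrrolidine exists. Substitution should beat elimination because the displacement is a five-membered intramolecular one by a weakly basic amine.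

Step 11
Reactants: 24 methyl (3S,9R,9aS)-9-{(1S)-1-[(2R,4S)-4-methyl-5-oxooxolan-2-yl]propyl}-2,3,5,8,9,9a-hexahydro-1H-pyrrolo[1,2-a]azepine-3-carboxylate
Product: 25 (3S,9R,9aS)-9-{(1S)-1-[(2R,4S)-4-methyl-5-oxooxolan-2-yl]propyl}-2,3,5,8,9,9a-hexahydro-1H-pyrrolo[1,2-a]azepine-3-carboxylic acid hydrochloride
Conditions: 6 M aqueous HCl, 70 °C; evaporation
Reagents that add atoms: water, O; hydrogen chloride, Cl
Why: Acid-catalysed ester hydrolysis frees the carboxyl group while the γ-lactone stays closed (or recloses on concentration), and the base-sensitive C13 center is never exposed to base.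

Step 12
Reactants: 26 3-methylfuran-2(5H)-one
Product: 27 triisopropyl[(3-methylfuran-2-yl)oxy]silane
Conditions: i-Pr3SiOSO2CF3, Et3N, CH2Cl2, 0 °C
Reagents that add atoms: triisopropylsilyl trifluoromethanesulfonate, CC(C)[Si](OS(=O)(=O)C(F)(F)F)(C(C)C)C(C)C
Why: Soft enolization and O-silylation of the butenolide gives the 2-silyloxyfuran, the dienol silyl ether used as the vinylogous nucleophile.

Step 13
Reactants: 25 (3S,9R,9aS)-9-{(1S)-1-[(2R,4S)-4-methyl-5-oxooxolan-2-yl]propyl}-2,3,5,8,9,9a-hexahydro-1H-pyrrolo[1,2-a]azepine-3-carboxylic acid hydrochloride; 27 triisopropyl[(3-methylfuran-2-yl)oxy]silane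
Product: 29 (5S)-3-methyl-5-[(3S,9R,9aS)-9-{(1S)-1-[(2R,4S)-4-methyl-5-oxooxolan-2-yl]propyl}-2,3,5,8,9,9a-hexahydro-1H-pyrrolo[1,2-a]azepin-3-yl]furan-2(5H)-one, via bicyclic iminium chloride 28 (not isolated)
Conditions: POCl3, DMF, 0 °C → rt (CO evolution); then 27, CH2Cl2, −40 °C → rt; aqueous NaHCO3
Reagents that add atoms: none
Why: Decarbonylation of the tertiary α-amino acid (acid chloride, acylium ion, loss of CO) should give the C3=N4 iminium ion, which undergoes a vinylogous Mannich reaction with the silyloxyfuran; attack on the pyrrolinium face opposite the C9a–C9 bond sets C3 as S (H3 trans to H9a), and the threo preference of cyclic iminium ions with 2-silyloxyfurans, documented for this 1-azabicyclo[5.3.0]decane ring system, sets C18 as S.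

Step 14
Reactants: 29 (5S)-3-methyl-5-[(3S,9R,9aS)-9-{(1S)-1-[(2R,4S)-4-methyl-5-oxooxolan-2-yl]propyl}-2,3,5,8,9,9a-hexahydro-1H-pyrrolo[1,2-a]azepin-3-yl]furan-2(5H)-one
Product: 30 (3S,5S)-3-methyl-5-[(3S,9R,9aS)-9-{(1S)-1-[(2R,4S)-4-methyl-5-oxooxolan-2-yl]propyl}octahydro-1H-pyrrolo[1,2-a]azepin-3-yl]oxolan-2-one (target)
Conditions: H2 (3 atm), 5% Rh/Al2O3, EtOAc, rt
Reagents that add atoms: none
Why: Heterogeneous hydrogenation should saturate both alkenes, with hydrogen adding to the butenolide face opposite the bulky C18 substituent so that the C20 methyl ends up cis to it (S), while reduction of C6=C7 creates no stereocenter.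

**Compound list**

1 | (S)-4-benzyl-1,3-oxazolidin-2-one | O=C1OC[C@H](Cc2ccccc2)N1 | starting material
2 | 5-(trimethylsilyl)pent-4-ynoic acid | C[Si](C)(C)C#CCCC(=O)O | starting material
3 | 5-(trimethylsilyl)pent-4-ynoic pivalic anhydride | C[Si](C)(C)C#CCCC(=O)OC(=O)C(C)(C)C | intermediate
4 | (S)-4-benzyl-3-[5-(trimethylsilyl)pent-4-ynoyl]-1,3-oxazolidin-2-one | C[Si](C)(C)C#CCCC(=O)N1C(=O)OC[C@@H]1Cc1ccccc1 | intermediate
5 | tert-butyl (S)-2-hydroxybutanoate | CC[C@H](O)C(=O)OC(C)(C)C | starting material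
6 | tert-butyl (S)-2-(trifluoromethanesulfonyloxy)butanoate | CC[C@H](OS(=O)(=O)C(F)(F)F)C(=O)OC(C)(C)C | intermediate
7 | sodium (Z)-enolate of 4 | [Na+].[O-]/C(=C\CC#C[Si](C)(C)C)N1C(=O)OC[C@@H]1Cc1ccccc1 | intermediate
8 | tert-butyl (2S,3R)-3-{[(S)-4-benzyl-2-oxo-1,3-oxazolidin-3-yl]carbonyl}-2-ethyl-6-(trimethylsilyl)hex-5-ynoate | CC[C@@H]([C@H](C(=O)N1C(=O)OC[C@@H]1Cc1ccccc1)CC#C[Si](C)(C)C)C(=O)OC(C)(C)C | intermediate
9 | methyl (R)-3-bromo-2-methylpropanoate | COC(=O)[C@@H](C)CBr | starting material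
10 | [(R)-3-methoxy-2-methyl-3-oxopropyl]zinc bromide | COC(=O)[C@@H](C)C[Zn]Br | intermediate
11 | (2S,3R)-3-{[(S)-4-benzyl-2-oxo-1,3-oxazolidin-3-yl]carbonyl}-2-ethyl-6-(trimethylsilyl)hex-5-ynoyl chloride | CC[C@@H]([C@H](C(=O)N1C(=O)OC[C@@H]1Cc1ccccc1)CC#C[Si](C)(C)C)C(Cl)=O | intermediate
12 | methyl (2S,5S,6R)-6-{[(S)-4-benzyl-2-oxo-1,3-oxazolidin-3-yl]carbonyl}-5-ethyl-2-methyl-4-oxo-9-(trimethylsilyl)non-8-ynoate | CC[C@@H]([C@H](C(=O)N1C(=O)OC[C@@H]1Cc1ccccc1)CC#C[Si](C)(C)C)C(=O)C[C@H](C)C(=O)OC | intermediate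
13 | methyl (2S,5S,6R)-5-ethyl-6-[(ethylsulfanyl)carbonyl]-2-methyl-4-oxo-9-(trimethylsilyl)non-8-ynoate | CC[C@@H]([C@H](C(=O)SCC)CC#C[Si](C)(C)C)C(=O)C[C@H](C)C(=O)OC | intermediate
14 | methyl (S)-2-[(tert-butoxycarbonyl)amino]-4-iodobutanoate | COC(=O)[C@H](CCI)NC(=O)OC(C)(C)C | starting material
15 | {(S)-3-[(tert-butoxycarbonyl)amino]-4-methoxy-4-oxobutyl}zinc iodide | COC(=O)[C@H](CC[Zn]I)NC(=O)OC(C)(C)C | intermediate
16 | dimethyl (2S,5S,6R,10S)-10-[(tert-butoxycarbonyl)amino]-5-ethyl-2-methyl-4,7-dioxo-6-[3-(trimethylsilyl)prop-2-yn-1-yl]undecanedioate | CC[C@@H]([C@H](C(=O)CC[C@H](NC(=O)OC(C)(C)C)C(=O)OC)CC#C[Si](C)(C)C)C(=O)C[C@H](C)C(=O)OC | intermediate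
17 | dimethyl (2S,4R,5S,6R,7R,10S)-10-[(tert-butoxycarbonyl)amino]-5-ethyl-4,7-dihydroxy-2-methyl-6-[3-(trimethylsilyl)prop-2-yn-1-yl]undecanedioate | CC[C@@H]([C@H]([C@H](O)CC[C@H](NC(=O)OC(C)(C)C)C(=O)OC)CC#C[Si](C)(C)C)[C@H](O)C[C@H](C)C(=O)OC | intermediate
18 | methyl (2S,5R,6R,7S)-2-[(tert-butoxycarbonyl)amino]-5-hydroxy-7-[(2R,4S)-4-methyl-5-oxooxolan-2-yl]-6-[3-(trimethylsilyl)prop-2-yn-1-yl]nonanoate | CC[C@@H]([C@H]([C@H](O)CC[C@H](NC(=O)OC(C)(C)C)C(=O)OC)CC#C[Si](C)(C)C)[C@H]1C[C@H](C)C(=O)O1 | intermediate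
19 | methyl (2S,5R,6R,7S)-2-[(tert-butoxycarbonyl)amino]-5-hydroxy-7-[(2R,4S)-4-methyl-5-oxooxolan-2-yl]-6-[(Z)-3-(trimethylsilyl)prop-2-en-1-yl]nonanoate | CC[C@@H]([C@H]([C@H](O)CC[C@H](NC(=O)OC(C)(C)C)C(=O)OC)C/C=C\[Si](C)(C)C)[C@H]1C[C@H](C)C(=O)O1 | intermediate
20 | methyl (2S,5R,6R,7S)-2-[(tert-butoxycarbonyl)amino]-5-(methanesulfonyloxy)-7-[(2R,4S)-4-methyl-5-oxooxolan-2-yl]-6-[(Z)-3-(trimethylsilyl)prop-2-en-1-yl]nonanoate | CC[C@@H]([C@H]([C@H](OS(C)(=O)=O)CC[C@H](NC(=O)OC(C)(C)C)C(=O)OC)C/C=C\[Si](C)(C)C)[C@H]1C[C@H](C)C(=O)O1 | intermediate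
21 | ammonium trifluoroacetate of the N-deprotected mesylate (2S,5R,6R,7S) | CC[C@@H]([C@H]([C@H](OS(C)(=O)=O)CC[C@H]([NH3+])C(=O)OC)C/C=C\[Si](C)(C)C)[C@H]1C[C@H](C)C(=O)O1.[O-]C(=O)C(F)(F)F | intermediate
22 | methyl (2S,5S)-5-{(1Z,4R,5S)-5-[(2R,4S)-4-methyl-5-oxooxolan-2-yl]-1-(trimethylsilyl)hept-1-en-4-yl}pyrrolidine-2-carboxylate | CC[C@@H]([C@H]([C@@H]1CC[C@@H](C(=O)OC)N1)C/C=C\[Si](C)(C)C)[C@H]1C[C@H](C)C(=O)O1 | intermediate
23 | N-methyleneiminium methanesulfonate of 22 | CC[C@@H]([C@H]([C@@H]1CC[C@@H](C(=O)OC)[N+]1=C)C/C=C\[Si](C)(C)C)[C@H]1C[C@H](C)C(=O)O1.CS(=O)(=O)[O-] | intermediate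
24 | methyl (3S,9R,9aS)-9-{(1S)-1-[(2R,4S)-4-methyl-5-oxooxolan-2-yl]propyl}-2,3,5,8,9,9a-hexahydro-1H-pyrrolo[1,2-a]azepine-3-carboxylate | CC[C@@H]([C@H]1CC=CCN2[C@H]1CC[C@H]2C(=O)OC)[C@H]1C[C@H](C)C(=O)O1 | intermediate
25 | (3S,9R,9aS)-9-{(1S)-1-[(2R,4S)-4-methyl-5-oxooxolan-2-yl]propyl}-2,3,5,8,9,9a-hexahydro-1H-pyrrolo[1,2-a]azepine-3-carboxylic acid hydrochloride | CC[C@@H]([C@H]1CC=CCN2[C@H]1CC[C@H]2C(=O)O)[C@H]1C[C@H](C)C(=O)O1.Cl | intermediate
26 | 3-methylfuran-2(5H)-one | CC1=CCOC1=O | starting material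
27 | triisopropyl[(3-methylfuran-2-yl)oxy]silane | Cc1ccoc1O[Si](C(C)C)(C(C)C)C(C)C | intermediate
28 | bicyclic C3=N4 iminium chloride (9R,9aS) derived from 25 | CC[C@@H]([C@H]1CC=CC[N+]2=CCC[C@@H]12)[C@H]1C[C@H](C)C(=O)O1.[Cl-] | intermediate
29 | (5S)-3-methyl-5-[(3S,9R,9aS)-9-{(1S)-1-[(2R,4S)-4-methyl-5-oxooxolan-2-yl]propyl}-2,3,5,8,9,9a-hexahydro-1H-pyrrolo[1,2-a]azepin-3-yl]furan-2(5H)-one | CC[C@@H]([C@H]1CC=CCN2[C@H]1CC[C@H]2[C@@H]1C=C(C)C(=O)O1)[C@H]1C[C@H](C)C(=O)O1 | intermediate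
30 | (3S,5S)-3-methyl-5-[(3S,9R,9aS)-9-{(1S)-1-[(2R,4S)-4-methyl-5-oxooxolan-2-yl]propyl}octahydro-1H-pyrrolo[1,2-a]azepin-3-yl]oxolan-2-one | CC[C@@H]([C@H]1CCCCN2[C@H]1CC[C@H]2[C@@H]1C[C@H](C)C(=O)O1)[C@H]1C[C@H](C)C(=O)O1 | target

**Step count and risks**

Total step count: 14. Longest linear sequence: 12 steps (steps 1, 3 to 11, 13 and 14); steps 2 and 12 are one-step side branches.

Steps most likely to fail:

1. Step 10. The seven-membered cationic closure may be slower than side reactions of the iminium ion (oligomerization, ylide formation next to the ester) or than protodesilylation of the vinylsilane. The fallback builds the azepine stepwise by metathesis instead of by cationic closure. It sets out from 20: Boc removal and base without formaldehyde give pyrrolidine 22, now isolated. N-Allylation (allyl bromide, K2CO3, MeCN) gives the N-allyl pyrrolidine F1. Protodesilylation (TsOH·H2O, wet MeCN, 80 °C) gives the diene F2. Ring-closing metathesis of its TsOH salt with second-generation Grubbs catalyst RuCl2(=CHPh)(PCy3)(H2IMes) in CH2Cl2 at 40 °C comes back to the route at 24.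

2. Step 7. Facial selectivity at the C9a ketone may be poor, because there the catalyst has to override the intrinsic bias of the substrate. The fallback uses substrate control followed by a double inversion. It sets out from 16: LiBH(s-Bu)3 in THF at −78 °C (Felkin–Anh attack at both ketones) gives the diol F3, which lactonizes with pyridinium p-toluenesulfonate to the C9a-epimeric hydroxy lactone F4. Semihydrogenation as in step 8 gives the vinylsilane F5. Appel bromination (CBr4, PPh3, CH2Cl2, 0 °C) with inversion gives the bromide F6. TFA and then (CH2O)n, i-Pr2NEt, MeCN as in step 10 proceed through the ammonium salt F7, then 22 and 23, and come back to the route at 24.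

3. Step 13. The vinylogous Mannich addition may show low threo/erythro or facial selectivity, or the iminium ion may be lost by tautomerization to the enamine. The fallback keeps C3 of 24, which already has the target configuration, and builds the lactone on its carboxyl carbon. It sets out from 24: NaBH4 in MeOH at 0 °C (α-amino ester faster than γ-lactone) gives the amino alcohol F8. Swern oxidation gives the amino aldehyde F9. Barbier allylation with methyl 2-(bromomethyl)acrylate and Zn dust in THF/aqueous NH4Cl (chelation through N4 and the aldehyde oxygen, syn adduct), with lactonization in the same pot, gives the α-methylene lactone F10. Hydrogenation under the conditions of step 14 comes back to the route at 30.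

**Further compounds**

F1 | step 10 | methyl (2S,5S)-1-allyl-5-{(1Z,4R,5S)-5-[(2R,4S)-4-methyl-5-oxooxolan-2-yl]-1-(trimethylsilyl)hept-1-en-4-yl}pyrrolidine-2-carboxylate | CC[C@@H]([C@H]([C@@H]1CC[C@@H](C(=O)OC)N1CC=C)C/C=C\[Si](C)(C)C)[C@H]1C[C@H](C)C(=O)O1
F2 | step 10 | methyl (2S,5S)-1-allyl-5-{(4R,5S)-5-[(2R,4S)-4-methyl-5-oxooxolan-2-yl]hept-1-en-4-yl}pyrrolidine-2-carboxylate | CC[C@@H]([C@H]([C@@H]1CC[C@@H](C(=O)OC)N1CC=C)CC=C)[C@H]1C[C@H](C)C(=O)O1
F3 | step 7 | dimethyl (2S,4R,5S,6R,7S,10S)-10-[(tert-butoxycarbonyl)amino]-5-ethyl-4,7-dihydroxy-2-methyl-6-[3-(trimethylsilyl)prop-2-yn-1-yl]undecanedioate | CC[C@@H]([C@H]([C@@H](O)CC[C@H](NC(=O)OC(C)(C)C)C(=O)OC)CC#C[Si](C)(C)C)[C@H](O)C[C@H](C)C(=O)OC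
F4 | step 7 | methyl (2S,5S,6R,7S)-2-[(tert-butoxycarbonyl)amino]-5-hydroxy-7-[(2R,4S)-4-methyl-5-oxooxolan-2-yl]-6-[3-(trimethylsilyl)prop-2-yn-1-yl]nonanoate | CC[C@@H]([C@H]([C@@H](O)CC[C@H](NC(=O)OC(C)(C)C)C(=O)OC)CC#C[Si](C)(C)C)[C@H]1C[C@H](C)C(=O)O1
F5 | step 7 | methyl (2S,5S,6R,7S)-2-[(tert-butoxycarbonyl)amino]-5-hydroxy-7-[(2R,4S)-4-methyl-5-oxooxolan-2-yl]-6-[(Z)-3-(trimethylsilyl)prop-2-en-1-yl]nonanoate | CC[C@@H]([C@H]([C@@H](O)CC[C@H](NC(=O)OC(C)(C)C)C(=O)OC)C/C=C\[Si](C)(C)C)[C@H]1C[C@H](C)C(=O)O1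
F6 | step 7 | methyl (2S,5R,6R,7S)-5-bromo-2-[(tert-butoxycarbonyl)amino]-7-[(2R,4S)-4-methyl-5-oxooxolan-2-yl]-6-[(Z)-3-(trimethylsilyl)prop-2-en-1-yl]nonanoate | CC[C@@H]([C@H]([C@H](Br)CC[C@H](NC(=O)OC(C)(C)C)C(=O)OC)C/C=C\[Si](C)(C)C)[C@H]1C[C@H](C)C(=O)O1
F7 | step 7 | ammonium trifluoroacetate of the N-deprotected bromide F6 | CC[C@@H]([C@H]([C@H](Br)CC[C@H]([NH3+])C(=O)OC)C/C=C\[Si](C)(C)C)[C@H]1C[C@H](C)C(=O)O1.[O-]C(=O)C(F)(F)F
F8 | step 13 | (3S,5R)-5-{(1S)-1-[(3S,9R,9aS)-3-(hydroxymethyl)-2,3,5,8,9,9a-hexahydro-1H-pyrrolo[1,2-a]azepin-9-yl]propyl}-3-methyloxolan-2-one | CC[C@@H]([C@H]1CC=CCN2[C@H]1CC[C@H]2CO)[C@H]1C[C@H](C)C(=O)O1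
F9 | step 13 | (3S,9R,9aS)-9-{(1S)-1-[(2R,4S)-4-methyl-5-oxooxolan-2-yl]propyl}-2,3,5,8,9,9a-hexahydro-1H-pyrrolo[1,2-a]azepine-3-carbaldehyde | CC[C@@H]([C@H]1CC=CCN2[C@H]1CC[C@H]2C=O)[C@H]1C[C@H](C)C(=O)O1
F10 | step 13 | (5S)-3-methylidene-5-[(3S,9R,9aS)-9-{(1S)-1-[(2R,4S)-4-methyl-5-oxooxolan-2-yl]propyl}-2,3,5,8,9,9a-hexahydro-1H-pyrrolo[1,2-a]azepin-3-yl]oxolan-2-one | CC[C@@H]([C@H]1CC=CCN2[C@H]1CC[C@H]2[C@@H]1CC(=C)C(=O)O1)[C@H]1C[C@H](C)C(=O)O1
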